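## Analysis of the target

Broussoflavonol E (24) is a flavonol: ring A is fused to the pyranone ring C, which carries the 3-hydroxyl and the C4 carbonyl. Ring A has hydroxyls at C5 and C7 and a 2-methylbut-3-en-2-yl (1,1-dimethylallyl) group at C8. Ring B is attached at C2 and is fused through C3'/C4' to a 2,2-dimethyldihydropyran. It is therefore C6 of an 8-hydroxy-2,2-dimethylchroman that carries a prenyl group at its C5 (C2' of the flavonol).

The target has no stereocentre. The only stereocentres in the route are single, racemic ones in intermediates 17, 19 and 21, and all are lost before the end.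

The sensitive groups are:
- the trisubstituted prenyl alkene, which is easily protonated or oxidised;
- the 1,1-dimethylallyl group, which lies ortho to the 7-hydroxyl and can cyclise onto it under strong acid;
- the free flavonol and polyphenol, which are air-sensitive in base;
- the tertiary alkyl aryl ether of the chroman.

The difficulty is substitution density and regiochemistry. Both benzene rings are pentasubstituted. Ring A is a phloroglucinol in which C6 and C8 are electronically alike, yet a quaternary carbon must be placed at C8, between O7 and O1, and not at C6.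

The strategy rests on the O1–C8a bond of ring C. C8a lies between C4a and the tert-alkyl-bearing C8, so this bond is the most crowded bond of ring C and the one that decides C8 versus C6. If the carbon that becomes C8a carries fluorine in a benzoic acid building block, that decision is made before ring C exists.

## Retrosynthetic reasoning

**24 back to 22.** The last two operations remove only protecting groups. O3, O7 and O5' are carried as methoxymethyl ethers (23), which fall together under mild protic acid. O5 is carried as the single methyl ether of 22. It sits peri to the C4 carbonyl, so chelation singles it out. No skeletal bond is involved. The forward reactions must spare both alkenes, so the Lewis-acid step is run on fully protected 22 and the protic acid comes last.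

**22 back to 20 and 8 (through 21).** Ring C is cut at C3–C4 and at O1–C8a. The ring B ketone 20 supplies C2, C3, the 3-oxygen and, as its carbonyl oxygen, O1. The ring A acid chloride 8 supplies C4 and has fluorine on the future C8a. The classical cut at O1–C2 was not chosen: it would need a ring A phenol in which the tert-alkyl group had already been placed selectively between two of three similar phloroglucinol oxygens. With a fluorine substituent as placeholder for O1, the regiochemistry becomes a property of an arene that can be built unambiguously. The cut is also convergent, since both halves arrive fully substituted. The forward reaction must acylate the enolate of 20 at carbon to give 21 and then substitute the fluorine at a crowded carbon.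

**8 back to 1 and 2.** Acid chloride 8 comes from acid 7 and ester 6. The methoxy group of 6 is traced back to a second fluorine in 5. In 5 both fluorines flank the ester, but one has an unsubstituted neighbour and the other lies next to the quaternary carbon. Displacement is therefore placed after the quaternary carbon is in, and sterics choose the right fluorine. The aryl–C(quaternary) bond is cut back, through phenol 4, to the O-prenyl ether 3 by a sigmatropic shift. In 3 the two ortho positions are identical by symmetry and the para position is blocked by the ester, so the rearrangement needs no regiocontrol. Introducing the methoxy group first would make the two ortho positions different and force the rearrangement to choose. Ether 3 comes from the commercial phenol 1 and prenyl bromide 2.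

**20 back to 15 and 16.** The ketone comes from alcohol 19 by oxidation. The aryl–prenyl bond is cut to aryl bromide 17 and 2, by way of the metalated species 18. The bond between the carbinol carbon and the alkoxymethyl carbon is cut to aldehyde 15 and the one-carbon stannane 16. Aldehyde and bromine are ortho to each other from the starting material onwards. Adding the one-carbon unit first turns the aldehyde into an alkoxide that needs no protection during metalation.

**15 back to 9 and 10.** The methoxymethyl ether of 15 replaces the methyl ether of 13 by way of phenol 14. The exchange is made while the molecule is small and has no alkene. Chroman 13 comes from chromene 12 by saturation of one double bond. Chromene 12 comes from the aryl propargyl ether 11 by a sigmatropic cascade, and 11 from 6-bromovanillin 9 and the propargylic chloride 10. In 11 only one ortho position is free, so the pyran ring can fuse in only one direction. Starting material 9 already has the aldehyde, the bromine and the two oxygens in the right places.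

## Alternatives that were turned down

**Alternative 1: ring A by cyclobutenone benzannulation.**
- Disconnection: ring A is built from acyclic parts. 3-Ethoxycyclobut-2-en-1-one A1 and the silyl ynol ether A2, which carries the 1,1-dimethylallyl carbon on the alkyne, would give the phenol A3.
- Key step: on heating, A1 opens to a vinylketene. This adds A2 across the ketene C=C bond, with the nucleophilic alkyne carbon bonding to the ketene carbon. The new cyclobutenone opens again, the dienylketene closes by a 6π process and tautomerises.
- For: in A3 the free hydroxyl is the future O1 on C8a, the ethoxy group the future O5 and the silyloxy group the future O7. The quaternary carbon lies between hydroxyl and silyloxy. Placement is absolute, all three oxygens are differentiated, and no substitution at a crowded arene carbon is needed. On these points it is stronger than the chosen strategy.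
- Against: A2 is not an article of commerce and needs several steps. The benzannulation delivers only ring A. Ring C would still need acylation at C4a in competition with C6, a condensation with a ring B partner, and separate introduction of the 3-oxygen. The C5 ethyl ether would need the same chelation-assisted cleavage as the methyl ether of 22.
- Comparison: the chosen route gets the same regiochemical certainty from the commercial difluorobenzoate 1 in six ordinary steps, and its key step both joins the halves and closes ring C.

**Alternative 2: the chroman by quinone methide cycloaddition.**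
- Disconnection: the chroman O1–C2 and C3–C4 bonds (chroman numbering). The hydroxymethyl phenol A4, which would come from 9 by hydroxymethylation, is combined with 2-methylpropene A5.
- Key step: thermal loss of water from A4 gives an ortho-quinone methide. This adds A5 in an inverse-demand [4+2] cycloaddition, with the methylene terminus of A5 bonding to the methide carbon. The product is the chroman aldehyde A6, which is the same compound as 13.
- For: the saturated ring is reached directly, with no hydrogenation next to an aryl bromide. From 9 it would take two steps where the chosen route takes three (steps 7 to 9). On step count to this fragment it is at least as good.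
- Against: A4 requires hydroxymethylation of a deactivated phenol at the position squeezed between hydroxyl and bromine. The electron-poor quinone methide can also be trapped by the phenol or oligomerise. A5 is a gas that must be held under pressure at high temperature.
- Comparison: this is a rival only for one fragment. It does nothing for ring C or the crowded O1–C8a bond, which would still need the chosen key step. The chosen route keeps the intramolecular propargyl ether rearrangement, whose regiochemistry is fixed by the single free ortho position and which runs in ordinary glassware.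

**Alternative 3: ring C by aryne insertion into an arylpropiolic acid.**
- Disconnection: O1–C8a, C4a–C4 and O1–C2. The partners are the silyl aryl triflate A7, as precursor of a 3,5-dialkoxy aryne, and the ring B arylpropiolic acid A8.
- Key step: a fluoride source releases the aryne from A7. The carboxylate oxygen of A8 adds to the aryne carbon remote from the flanking alkoxy group. The aryl anion attacks the acyl carbon, a formal insertion into the C–O bond. The resulting ortho-hydroxyaryl ynone closes in a 6-endo-dig manner to flavone A9.
- For: three bonds form in one mild operation, and the alkoxy-directed aryne addition gives the correct 5,7-dioxygenation. In bonds formed per step and in mildness it is stronger than the chosen strategy.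
- Against: A9 has neither the C8 substituent nor the 3-oxygen. An aryne already bearing the quaternary carbon would have to accept the nucleophile at the carbon next to it. The 1,1-dimethylallyl group would therefore be introduced late, by rearrangement of a 7-O-prenyl ether. This requires telling O7 from O5 in a bis(methoxymethyl) ether and then gives C8 and C6 products. C3 would have to be oxidised in the presence of two electron-rich alkenes.
- Comparison: the chosen strategy accepts one hindered substitution, but every substituent, including the 3-oxygen, is in place when ring C closes.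

Key step: step 15

Remark: 3-chloro-3-methylbut-1-yne 10 and tributyl[(methoxymethoxy)methyl]stannane 16 are treated as purchased reagents.

## Route

Step 1
Reactants: 1 methyl 2,6-difluoro-4-hydroxybenzoate; 2 1-bromo-3-methylbut-2-ene (prenyl bromide)
Product: 3 methyl 2,6-difluoro-4-[(3-methylbut-2-en-1-yl)oxy]benzoate
Conditions: K2CO3, acetone, reflux
Reagents that add atoms: none
Why: Williamson ether synthesis; the acidic phenol is ionised by K2CO3 and the allylic bromide reacts at oxygen, while the fluorines stay because the phenoxide ring is electron-rich and the phenoxide a weak nucleophile.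

Step 2
Reactants: 3 methyl 2,6-difluoro-4-[(3-methylbut-2-en-1-yl)oxy]benzoate
Product: 4 methyl 2,6-difluoro-4-hydroxy-3-(2-methylbut-3-en-2-yl)benzoate
Conditions: PhNEt2, 190 °C (sealed tube)
Reagents that add atoms: none
Why: Aromatic Claisen rearrangement, a [3,3] shift with allyl inversion followed by tautomerisation, gives the ortho 1,1-dimethylallyl phenol; the two ortho carbons are equivalent by symmetry and the para carbon bears the ester, so only one constitution can result.

Step 3
Reactants: 4 methyl 2,6-difluoro-4-hydroxy-3-(2-methylbut-3-en-2-yl)benzoate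
Product: 5 methyl 2,6-difluoro-4-(methoxymethoxy)-3-(2-methylbut-3-en-2-yl)benzoate
Conditions: MOMCl, i-Pr2NEt, CH2Cl2, 0 °C → rt
Reagents that add atoms: chloromethyl methyl ether (MOMCl), COCCl
Why: O-Alkylation of the acidic phenol with the reactive chloromethyl ether; the ether is needed because a phenoxide would shut down the substitution of step 4.

Step 4
Reactants: 5 methyl 2,6-difluoro-4-(methoxymethoxy)-3-(2-methylbut-3-en-2-yl)benzoate
Product: 6 methyl 2-fluoro-6-methoxy-4-(methoxymethoxy)-3-(2-methylbut-3-en-2-yl)benzoate
Conditions: NaOMe, MeOH–THF, 50 °C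
Reagents that add atoms: sodium methoxide, [Na+].[O-]C
Why: Nucleophilic aromatic substitution activated by the ortho ester; both fluorines are electronically alike, but the one at C6 has an unsubstituted neighbour and the one at C2 is shielded by the quaternary carbon, so substitution should stop after C6. Methoxide on a methyl ester makes transesterification invisible.

Step 5
Reactants: 6 methyl 2-fluoro-6-methoxy-4-(methoxymethoxy)-3-(2-methylbut-3-en-2-yl)benzoate
Product: 7 2-fluoro-6-methoxy-4-(methoxymethoxy)-3-(2-methylbut-3-en-2-yl)benzoic acid
Conditions: LiOH, THF–MeOH–H2O, 60 °C; then 1 M HCl to pH 3, 0 °C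
Reagents that add atoms: lithium hydroxide, [Li+].[OH-]
Why: Saponification of the hindered benzoate by acyl attack of hydroxide; the remaining fluorine is shielded and the carboxylate formed deactivates the ring, and brief cold acidification leaves the aryl methoxymethyl ether intact.

Step 6
Reactants: 7 2-fluoro-6-methoxy-4-(methoxymethoxy)-3-(2-methylbut-3-en-2-yl)benzoic acid
Product: 8 2-fluoro-6-methoxy-4-(methoxymethoxy)-3-(2-methylbut-3-en-2-yl)benzoyl chloride
Conditions: 1-chloro-N,N,2-trimethylprop-1-en-1-amine, CH2Cl2, 0 °C → rt; used crude
Reagents that add atoms: 1-chloro-N,N,2-trimethylprop-1-en-1-amine, CC(C)=C(Cl)N(C)C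
Why: Acid chloride formation with an α-chloroenamine under neutral conditions; no HCl is released, so the methoxymethyl ether and the alkene are not exposed to acid.

Step 7
Reactants: 9 2-bromo-4-hydroxy-5-methoxybenzaldehyde (6-bromovanillin); 10 3-chloro-3-methylbut-1-yne
Product: 11 2-bromo-5-methoxy-4-[(2-methylbut-3-yn-2-yl)oxy]benzaldehyde
Conditions: DBU, CuCl2·2H2O (cat.), MeCN, 0 °C → rt
Reagents that add atoms: none
Why: Copper-catalysed O-alkylation of a phenol with a tertiary propargylic chloride, the standard entry to aryl 1,1-dimethylpropargyl ethers; it works best with acidic phenols such as 9.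

Step 8
Reactants: 11 2-bromo-5-methoxy-4-[(2-methylbut-3-yn-2-yl)oxy]benzaldehyde
Product: 12 5-bromo-8-methoxy-2,2-dimethyl-2H-chromene-6-carbaldehyde
Conditions: PhNEt2, 185 °C
Reagents that add atoms: none
Why: Aromatic propargyl Claisen rearrangement, then enolisation, 1,5-hydrogen shift and oxa-6π electrocyclisation, gives the 2,2-dimethyl-2H-chromene; the only free ortho carbon is the one between oxygen and bromine, so the ring can fuse in one direction only.

Step 9
Reactants: 12 5-bromo-8-methoxy-2,2-dimethyl-2H-chromene-6-carbaldehyde
Product: 13 5-bromo-8-methoxy-2,2-dimethylchroman-6-carbaldehyde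
Conditions: H2 (1 atm), 10% Pd/C, Ph2S (cat.), EtOAc, rt
Reagents that add atoms: none
Why: Catalytic hydrogenation of the cis-disubstituted styrenic C3=C4 bond; Pd/C moderated by Ph2S is known to saturate alkenes while leaving aryl bromides and aromatic aldehydes untouched.

Step 10
Reactants: 13 5-bromo-8-methoxy-2,2-dimethylchroman-6-carbaldehyde
Product: 14 5-bromo-8-hydroxy-2,2-dimethylchroman-6-carbaldehyde
Conditions: BBr3, CH2Cl2, −78 → 0 °C; aq. NaHCO3
Reagents that add atoms: none
Why: Lewis-acid cleavage of the aryl methyl ether; boron binds the methoxy oxygen and bromide removes the methyl group by SN2. At low temperature 2,2-dimethylchroman rings are known to survive this reagent, and the bromine and the aldehyde are inert.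

Step 11
Reactants: 14 5-bromo-8-hydroxy-2,2-dimethylchroman-6-carbaldehyde
Product: 15 5-bromo-8-(methoxymethoxy)-2,2-dimethylchroman-6-carbaldehyde
Conditions: MOMCl, i-Pr2NEt, CH2Cl2, rt
Reagents that add atoms: chloromethyl methyl ether (MOMCl), COCCl
Why: O-Alkylation of the phenol; this puts on ring B the same acid-labile group as on O3 and O7, so that one final operation frees all three.

Step 12
Reactants: 15 5-bromo-8-(methoxymethoxy)-2,2-dimethylchroman-6-carbaldehyde; 16 tributyl[(methoxymethoxy)methyl]stannane
Product: 17 1-[5-bromo-8-(methoxymethoxy)-2,2-dimethylchroman-6-yl]-2-(methoxymethoxy)ethan-1-ol (racemic)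
Conditions: 16, n-BuLi, THF, −78 °C; then 15, −78 °C; aq. NH4Cl
Reagents that add atoms: none
Why: Tin–lithium exchange on 16 gives an α-alkoxy organolithium that adds to the aldehyde much faster than it exchanges with the aryl bromide. The carbinol stereocentre forms as the racemate and is removed in step 14.

Step 13
Reactants: 17 1-[5-bromo-8-(methoxymethoxy)-2,2-dimethylchroman-6-yl]-2-(methoxymethoxy)ethan-1-ol; 2 1-bromo-3-methylbut-2-ene (prenyl bromide)
Product: 19 2-(methoxymethoxy)-1-[8-(methoxymethoxy)-2,2-dimethyl-5-(3-methylbut-2-en-1-yl)chroman-6-yl]ethan-1-ol (racemic), via aryllithium alkoxide 18 (not isolated)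
Conditions: n-BuLi (2.1 equiv), THF, −78 °C; CuBr·SMe2 (cat.); 2, −78 → 0 °C; aq. NH4Cl
Reagents that add atoms: none
Why: Deprotonation of the alcohol and bromine–lithium exchange give 18, whose aryl–metal bond is allylated by prenyl bromide under copper catalysis at the primary carbon. The lithium alkoxide is too weak a nucleophile at this temperature to be alkylated, and the existing stereocentre is not touched.

Step 14
Reactants: 19 2-(methoxymethoxy)-1-[8-(methoxymethoxy)-2,2-dimethyl-5-(3-methylbut-2-en-1-yl)chroman-6-yl]ethan-1-ol
Product: 20 2-(methoxymethoxy)-1-[8-(methoxymethoxy)-2,2-dimethyl-5-(3-methylbut-2-en-1-yl)chroman-6-yl]ethan-1-one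
Conditions: Dess–Martin periodinane, NaHCO3, CH2Cl2, rt
Reagents that add atoms: none
Why: Dess–Martin oxidation of the secondary benzylic alcohol under buffered conditions that spare both methoxymethyl ethers and the trisubstituted alkene; the racemic stereocentre disappears.

Step 15
Reactants: 20 2-(methoxymethoxy)-1-[8-(methoxymethoxy)-2,2-dimethyl-5-(3-methylbut-2-en-1-yl)chroman-6-yl]ethan-1-one; 8 2-fluoro-6-methoxy-4-(methoxymethoxy)-3-(2-methylbut-3-en-2-yl)benzoyl chloride
Product: 22 5-methoxy-3,7-bis(methoxymethoxy)-2-[8-(methoxymethoxy)-2,2-dimethyl-5-(3-methylbut-2-en-1-yl)chroman-6-yl]-8-(2-methylbut-3-en-2-yl)-4H-chromen-4-one, via fluoro diketone 21 (not isolated)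
Conditions: LiN(SiMe3)2 (2.2 equiv), THF, −78 °C; 8, −78 → 0 °C; then DMF, 90 °C
Reagents that add atoms: none
Why: LiN(SiMe3)2 converts 20 into its lithium enolate, which is acylated at carbon by 8 to give diketone 21 (C3–C4 bond), and the second equivalent of base holds 21 as its enolate. On heating in DMF the enolate oxygen that began as the carbonyl oxygen of 20 adds to C8a, the Meisenheimer intermediate is stabilised by the C4 carbonyl, and loss of fluoride completes the pyranone (O1–C8a bond). The closest known reaction type is the one-pot preparation of chromones and flavones from ketone enolates and 2-fluorobenzoyl chlorides by C-acylation and intramolecular SNAr. Ring C closes as a six-membered ring by attack on the C8a=C4a bond, which lies inside the new ring (a 6-endo-trig addition of the oxa-Michael kind), and fluoride leaves from an exocyclic position. No stereocentre is formed, and the C3 stereocentre of 21 is lost on enolisation. The step needs C- rather than O-acylation, which the lithium enolate in THF and the irreversible deprotonation of 21 favour, and it needs the ring oxygen on the carbon next to the tert-alkyl group, which is fixed because only that carbon carries fluorine. The methoxy group on the other ortho carbon is not displaced, because its adduct can only revert by expelling the much better diketonate leaving group. The alkoxy groups at C5 and C7 are meta to C8a and leave its electrophilicity intact, so only the steric shielding by the C8 substituent has to be overcome by heat.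

Step 16
Reactants: 22 5-methoxy-3,7-bis(methoxymethoxy)-2-[8-(methoxymethoxy)-2,2-dimethyl-5-(3-methylbut-2-en-1-yl)chroman-6-yl]-8-(2-methylbut-3-en-2-yl)-4H-chromen-4-one
Product: 23 5-hydroxy-3,7-bis(methoxymethoxy)-2-[8-(methoxymethoxy)-2,2-dimethyl-5-(3-methylbut-2-en-1-yl)chroman-6-yl]-8-(2-methylbut-3-en-2-yl)-4H-chromen-4-one
Conditions: MgI2·OEt2, THF, 60 °C; aq. NH4Cl
Reagents that add atoms: none
Why: Chelation-controlled dealkylation; magnesium binds between the C4 carbonyl and the peri 5-methoxy oxygen and iodide removes the methyl group by SN2. The alkenes do not react with MgI2, and loss of the chelated 3-O-methoxymethyl group would not matter because step 17 removes it anyway.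

Step 17
Reactants: 23 5-hydroxy-3,7-bis(methoxymethoxy)-2-[8-(methoxymethoxy)-2,2-dimethyl-5-(3-methylbut-2-en-1-yl)chroman-6-yl]-8-(2-methylbut-3-en-2-yl)-4H-chromen-4-one
Product: 24 3,5,7-trihydroxy-2-[8-hydroxy-2,2-dimethyl-5-(3-methylbut-2-en-1-yl)chroman-6-yl]-8-(2-methylbut-3-en-2-yl)-4H-chromen-4-one (Broussoflavonol E)
Conditions: HCl in MeOH (1.25 M), 40 °C
Reagents that add atoms: none
Why: Acid-catalysed acetal exchange of the three methoxymethyl ethers with methanol, the usual way to free prenylated flavonoids; the monosubstituted alkene of the 1,1-dimethylallyl group is slow to protonate and the ring B prenyl group has no neighbouring hydroxyl to trap a cation.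

## Compound list

1 | methyl 2,6-difluoro-4-hydroxybenzoate | COC(=O)c1c(F)cc(O)cc1F | starting material
2 | 1-bromo-3-methylbut-2-ene (prenyl bromide) | CC(C)=CCBr | starting material
3 | methyl 2,6-difluoro-4-[(3-methylbut-2-en-1-yl)oxy]benzoate | COC(=O)c1c(F)cc(OCC=C(C)C)cc1F | intermediate
4 | methyl 2,6-difluoro-4-hydroxy-3-(2-methylbut-3-en-2-yl)benzoate | COC(=O)c1c(F)cc(O)c(C(C)(C)C=C)c1F | intermediate
5 | methyl 2,6-difluoro-4-(methoxymethoxy)-3-(2-methylbut-3-en-2-yl)benzoate | COC(=O)c1c(F)cc(OCOC)c(C(C)(C)C=C)c1F | intermediate
6 | methyl 2-fluoro-6-methoxy-4-(methoxymethoxy)-3-(2-methylbut-3-en-2-yl)benzoate | COC(=O)c1c(OC)cc(OCOC)c(C(C)(C)C=C)c1F | intermediate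
7 | 2-fluoro-6-methoxy-4-(methoxymethoxy)-3-(2-methylbut-3-en-2-yl)benzoic acid | OC(=O)c1c(OC)cc(OCOC)c(C(C)(C)C=C)c1F | intermediate
8 | 2-fluoro-6-methoxy-4-(methoxymethoxy)-3-(2-methylbut-3-en-2-yl)benzoyl chloride | C=CC(C)(C)c1c(F)c(C(=O)Cl)c(OC)cc1OCOC | intermediate
9 | 2-bromo-4-hydroxy-5-methoxybenzaldehyde (6-bromovanillin) | O=Cc1cc(OC)c(O)cc1Br | starting material
10 | 3-chloro-3-methylbut-1-yne | CC(C)(Cl)C#C | starting material
11 | 2-bromo-5-methoxy-4-[(2-methylbut-3-yn-2-yl)oxy]benzaldehyde | O=Cc1cc(OC)c(OC(C)(C)C#C)cc1Br | intermediate
12 | 5-bromo-8-methoxy-2,2-dimethyl-2H-chromene-6-carbaldehyde | O=Cc1cc(OC)c2c(c1Br)C=CC(C)(C)O2 | intermediate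
13 | 5-bromo-8-methoxy-2,2-dimethylchroman-6-carbaldehyde | O=Cc1cc(OC)c2c(c1Br)CCC(C)(C)O2 | intermediate
14 | 5-bromo-8-hydroxy-2,2-dimethylchroman-6-carbaldehyde | O=Cc1cc(O)c2c(c1Br)CCC(C)(C)O2 | intermediate
15 | 5-bromo-8-(methoxymethoxy)-2,2-dimethylchroman-6-carbaldehyde | O=Cc1cc(OCOC)c2c(c1Br)CCC(C)(C)O2 | intermediate
16 | tributyl[(methoxymethoxy)methyl]stannane | CCCC[Sn](CCCC)(CCCC)COCOC | starting material
17 | 1-[5-bromo-8-(methoxymethoxy)-2,2-dimethylchroman-6-yl]-2-(methoxymethoxy)ethan-1-ol (racemic) | COCOCC(O)c1cc(OCOC)c2c(c1Br)CCC(C)(C)O2 | intermediate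
18 | aryllithium alkoxide from 17 (dilithio species; not isolated) | COCOCC(O[Li])c1cc(OCOC)c2c(c1[Li])CCC(C)(C)O2 | intermediate
19 | 2-(methoxymethoxy)-1-[8-(methoxymethoxy)-2,2-dimethyl-5-(3-methylbut-2-en-1-yl)chroman-6-yl]ethan-1-ol (racemic) | COCOCC(O)c1cc(OCOC)c2c(c1CC=C(C)C)CCC(C)(C)O2 | intermediate
20 | 2-(methoxymethoxy)-1-[8-(methoxymethoxy)-2,2-dimethyl-5-(3-methylbut-2-en-1-yl)chroman-6-yl]ethan-1-one | COCOCC(=O)c1cc(OCOC)c2c(c1CC=C(C)C)CCC(C)(C)O2 | intermediate
21 | 1-[2-fluoro-6-methoxy-4-(methoxymethoxy)-3-(2-methylbut-3-en-2-yl)phenyl]-2-(methoxymethoxy)-3-[8-(methoxymethoxy)-2,2-dimethyl-5-(3-methylbut-2-en-1-yl)chroman-6-yl]propane-1,3-dione (racemic; not isolated) | C=CC(C)(C)c1c(F)c(C(=O)C(OCOC)C(=O)c2cc(OCOC)c3c(c2CC=C(C)C)CCC(C)(C)O3)c(OC)cc1OCOC | intermediate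
22 | 5-methoxy-3,7-bis(methoxymethoxy)-2-[8-(methoxymethoxy)-2,2-dimethyl-5-(3-methylbut-2-en-1-yl)chroman-6-yl]-8-(2-methylbut-3-en-2-yl)-4H-chromen-4-one | C=CC(C)(C)c1c(OCOC)cc(OC)c2c(=O)c(OCOC)c(-c3cc(OCOC)c4c(c3CC=C(C)C)CCC(C)(C)O4)oc12 | intermediate
23 | 5-hydroxy-3,7-bis(methoxymethoxy)-2-[8-(methoxymethoxy)-2,2-dimethyl-5-(3-methylbut-2-en-1-yl)chroman-6-yl]-8-(2-methylbut-3-en-2-yl)-4H-chromen-4-one | C=CC(C)(C)c1c(OCOC)cc(O)c2c(=O)c(OCOC)c(-c3cc(OCOC)c4c(c3CC=C(C)C)CCC(C)(C)O4)oc12 | intermediate
24 | 3,5,7-trihydroxy-2-[8-hydroxy-2,2-dimethyl-5-(3-methylbut-2-en-1-yl)chroman-6-yl]-8-(2-methylbut-3-en-2-yl)-4H-chromen-4-one (Broussoflavonol E) | C=CC(C)(C)c1c(O)cc(O)c2c(=O)c(O)c(-c3cc(O)c4c(c3CC=C(C)C)CCC(C)(C)O4)oc12 | target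

## Step count and least certain steps

Total step count: 17. Longest linear sequence: 11 steps (steps 7 to 17, from 9). The ring A branch (steps 1 to 6, from 1) joins at step 15.

**Step 15 (key step).** The most likely failure is that ring closure stalls. The lithium diketonate is a chelated, weakly nucleophilic enolate, and C8a lies between the acyl-bearing carbon and a quaternary carbon. While closure waits, 21 can be cleaved by retro-Claisen attack, and part of 8 may already have been lost to O-acylation of the enolate.

The fallback separates the two events and replaces the acylation by an aldol addition. It sets out from ester 6 and ketone 20.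
- Reduction of 6 with i-Bu2AlH should give [2-fluoro-6-methoxy-4-(methoxymethoxy)-3-(2-methylbut-3-en-2-yl)phenyl]methanol F1.
- MnO2 should oxidise this to 2-fluoro-6-methoxy-4-(methoxymethoxy)-3-(2-methylbut-3-en-2-yl)benzaldehyde F2.
- The lithium enolate of 20 should add to F2 at −78 °C to give the β-hydroxy ketone (aldol adduct) F3. Only C-attack is possible here.
- Dess–Martin oxidation of F3 returns to the route at 21, now isolated.
- Ring closure to 22 is then run with Cs2CO3 in DMSO at 100 °C, as the free caesium enolate in a dipolar medium. The one-pot lithium protocol cannot offer these conditions.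

**Step 2.** The risk is further reaction of the product at the temperature of the rearrangement. The phenolic hydrogen can be transferred to the new terminal alkene (abnormal Claisen rearrangement), or the phenol can cyclise onto it, because the 1,1-dimethylallyl group sits directly ortho to the hydroxyl.

The fallback makes the aryl–C(quaternary) bond by cross-coupling. It sets out from 1 and returns at 5.
- Iodination of 1 with N-iodosuccinimide at the position ortho to the hydroxyl (the two are equivalent) should give methyl 2,6-difluoro-4-hydroxy-3-iodobenzoate F4.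
- MOMCl and i-Pr2NEt should convert this into methyl 2,6-difluoro-3-iodo-4-(methoxymethoxy)benzoate F5.
- A Suzuki–Miyaura coupling of F5 with the pinacol ester of prenylboronic acid should give 5. It would use Pd(OAc)2, a bulky dialkylbiarylphosphine, K3PO4 and aqueous THF, under the ligand-controlled conditions that transfer the allyl group at its substituted (γ) terminus.

**Step 13.** Two processes threaten this step: attack of the aryl–metal species at the substituted end of prenyl bromide (SN2' course, giving the branched isomer), and quenching or incomplete formation of the aryllithium next to the internal alkoxide.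

The fallback forms the aryl–prenyl bond by palladium catalysis before the side chain is extended. It sets out from 15 and returns at 19.
- Stille coupling of 15 with tributyl(3-methylbut-2-en-1-yl)stannane and Pd(PPh3)4 in DMF at 90 °C should give 8-(methoxymethoxy)-2,2-dimethyl-5-(3-methylbut-2-en-1-yl)chroman-6-carbaldehyde F6. Reductive elimination from the less hindered allylpalladium isomer gives the linear prenyl arene.
- Addition of the organolithium generated from 16, as in step 12, should then give 19.

**Step 16.** The risk is uneven loss of methoxymethyl groups during a slow demethylation. Magnesium is also held in the five-membered chelate between O3 and the C4 carbonyl, and this competes with the productive O4/O5 chelate.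

The fallback replaces the methyl ether by an allyl ether, which is removed without any Lewis acid. It sets out from 5 and returns at 23.
- Treatment of 5 with sodium prop-2-en-1-olate (allyl alcohol, NaH, THF, 50 °C), followed in the same flask by aqueous NaOH at 60 °C and acidification, should give 6-(allyloxy)-2-fluoro-4-(methoxymethoxy)-3-(2-methylbut-3-en-2-yl)benzoic acid F7.
- The reagent of step 6 should convert this into 6-(allyloxy)-2-fluoro-4-(methoxymethoxy)-3-(2-methylbut-3-en-2-yl)benzoyl chloride F8.
- Under the conditions of step 15, F8 and 20 should give, through the allyloxy fluoro diketone F9, the 5-(allyloxy)flavone F10.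
- The zerovalent palladium complex Pd(PPh3)4 with morpholine in THF at room temperature should remove the O-allyl group and give 23. The C-bound prenyl and 1,1-dimethylallyl groups cannot ionise under these conditions.

## Further compounds

F1 | step 15 | [2-fluoro-6-methoxy-4-(methoxymethoxy)-3-(2-methylbut-3-en-2-yl)phenyl]methanol | OCc1c(OC)cc(OCOC)c(C(C)(C)C=C)c1F
F2 | step 15 | 2-fluoro-6-methoxy-4-(methoxymethoxy)-3-(2-methylbut-3-en-2-yl)benzaldehyde | O=Cc1c(OC)cc(OCOC)c(C(C)(C)C=C)c1F
F3 | step 15 | 3-[2-fluoro-6-methoxy-4-(methoxymethoxy)-3-(2-methylbut-3-en-2-yl)phenyl]-3-hydroxy-2-(methoxymethoxy)-1-[8-(methoxymethoxy)-2,2-dimethyl-5-(3-methylbut-2-en-1-yl)chroman-6-yl]propan-1-one (mixture of racemic diastereomers) | C=CC(C)(C)c1c(F)c(C(O)C(OCOC)C(=O)c2cc(OCOC)c3c(c2CC=C(C)C)CCC(C)(C)O3)c(OC)cc1OCOC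
F4 | step 2 | methyl 2,6-difluoro-4-hydroxy-3-iodobenzoate | COC(=O)c1c(F)cc(O)c(I)c1F
F5 | step 2 | methyl 2,6-difluoro-3-iodo-4-(methoxymethoxy)benzoate | COC(=O)c1c(F)cc(OCOC)c(I)c1F
F6 | step 13 | 8-(methoxymethoxy)-2,2-dimethyl-5-(3-methylbut-2-en-1-yl)chroman-6-carbaldehyde | O=Cc1cc(OCOC)c2c(c1CC=C(C)C)CCC(C)(C)O2
F7 | step 16 | 6-(allyloxy)-2-fluoro-4-(methoxymethoxy)-3-(2-methylbut-3-en-2-yl)benzoic acid | OC(=O)c1c(OCC=C)cc(OCOC)c(C(C)(C)C=C)c1F
F8 | step 16 | 6-(allyloxy)-2-fluoro-4-(methoxymethoxy)-3-(2-methylbut-3-en-2-yl)benzoyl chloride | C=CCOc1cc(OCOC)c(C(C)(C)C=C)c(F)c1C(Cl)=O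
F9 | step 16 | 1-[6-(allyloxy)-2-fluoro-4-(methoxymethoxy)-3-(2-methylbut-3-en-2-yl)phenyl]-2-(methoxymethoxy)-3-[8-(methoxymethoxy)-2,2-dimethyl-5-(3-methylbut-2-en-1-yl)chroman-6-yl]propane-1,3-dione (racemic; not isolated) | C=CCOc1cc(OCOC)c(C(C)(C)C=C)c(F)c1C(=O)C(OCOC)C(=O)c1cc(OCOC)c2c(c1CC=C(C)C)CCC(C)(C)O2
F10 | step 16 | 5-(allyloxy)-3,7-bis(methoxymethoxy)-2-[8-(methoxymethoxy)-2,2-dimethyl-5-(3-methylbut-2-en-1-yl)chroman-6-yl]-8-(2-methylbut-3-en-2-yl)-4H-chromen-4-one | C=CC(C)(C)c1c(OCOC)cc(OCC=C)c2c(=O)c(OCOC)c(-c3cc(OCOC)c4c(c3CC=C(C)C)CCC(C)(C)O4)oc12
A1 | alternative 1 | 3-ethoxycyclobut-2-en-1-one | CCOC1=CC(=O)C1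
A2 | alternative 1 | [(3,3-dimethylpent-4-en-1-yn-1-yl)oxy]tri(propan-2-yl)silane | C=CC(C)(C)C#CO[Si](C(C)C)(C(C)C)C(C)C
A3 | alternative 1 | 5-ethoxy-2-(2-methylbut-3-en-2-yl)-3-[(triisopropylsilyl)oxy]phenol | CCOc1cc(O)c(C(C)(C)C=C)c(O[Si](C(C)C)(C(C)C)C(C)C)c1
A4 | alternative 2 | 2-bromo-4-hydroxy-3-(hydroxymethyl)-5-methoxybenzaldehyde | O=Cc1cc(OC)c(O)c(CO)c1Br
A5 | alternative 2 | 2-methylpropene | CC(C)=C
A6 | alternative 2 | 5-bromo-8-methoxy-2,2-dimethylchroman-6-carbaldehyde (identical with 13) | O=Cc1cc(OC)c2c(c1Br)CCC(C)(C)O2
A7 | alternative 3 | 3,5-bis(methoxymethoxy)-2-(trimethylsilyl)phenyl trifluoromethanesulfonate | COCOc1cc(OCOC)c([Si](C)(C)C)c(OS(=O)(=O)C(F)(F)F)c1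
A8 | alternative 3 | 3-[8-(methoxymethoxy)-2,2-dimethyl-5-(3-methylbut-2-en-1-yl)chroman-6-yl]prop-2-ynoic acid | OC(=O)C#Cc1cc(OCOC)c2c(c1CC=C(C)C)CCC(C)(C)O2
A9 | alternative 3 | 5,7-bis(methoxymethoxy)-2-[8-(methoxymethoxy)-2,2-dimethyl-5-(3-methylbut-2-en-1-yl)chroman-6-yl]-4H-chromen-4-one | COCOc1cc(OCOC)c2c(=O)cc(-c3cc(OCOC)c4c(c3CC=C(C)C)CCC(C)(C)O4)oc2c1
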